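**Plan**
- Cuts: (i) the aryl–acyl bond C6–C(=O) of the chromene, giving chromen-5-ol 6 and 4-methoxyphenylglyoxal, joined one oxidation level low as the benzoin; (ii) C5–OH back to C5–Br; (iii) the pyran ring (O1–C2 and C4–C4a) back to an aryl 1,1-dimethylpropargyl ether of 5-bromo-2-methoxyphenol.
- Enabling feature: the free C5–OH of the benzene ring lies next to C6–H, while its other ortho atom C4a is the pyran ring-fusion carbon and its para atom C8 carries OMe. A boron atom hung on O5 can therefore hand an aldehyde carbon only to C6.
- Forward order: O-propargylation; Claisen cascade to build the 2H-pyran ring; Br to OH at C5; phenylboronic acid ties O5 and the glyoxal aldehyde into a temporary 1,3,2-dioxaborin ring (absent from the target) as the C6–C bond forms; boron is then removed and the carbinol oxidised to the 1,2-diketone.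
- Helpers and their removal: C5–Br (keeps a single phenol oxygen during pyran closure, exchanged in step 3); the O–B–O ring and the carbinol oxidation level (both removed in step 5).
- Stereochemistry: the target has no stereocentre; the carbinol carbon of 9 and 10 is racemic and is erased by the final oxidation.

Key step: step 4

Step 1
Reactants: 1 5-bromo-2-methoxyphenol; 2 3-chloro-3-methylbut-1-yne
Product: 3 4-bromo-1-methoxy-2-[(2-methylbut-3-yn-2-yl)oxy]benzene
Conditions: K2CO3, KI (cat.), CuI (cat.), acetone, reflux
Reagents that add atoms: none
Why: Copper-assisted Williamson-type O-alkylation of the phenoxide by the tertiary propargylic chloride is the standard entry to aryl 1,1-dimethylpropargyl ethers, and the aryl bromide and methyl ether are inert to carbonate.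

Step 2
Reactants: 3 4-bromo-1-methoxy-2-[(2-methylbut-3-yn-2-yl)oxy]benzene
Product: 5 5-bromo-8-methoxy-2,2-dimethyl-2H-chromene, via ortho-allenylphenol 4 (not isolated)
Conditions: PhNEt2, 190 °C
Reagents that add atoms: none
Why: The aromatic propargyl Claisen rearrangement can reach only the free ortho carbon (the other bears OMe), and allenylphenol 4 should close by [1,5]-H shift and oxa-6π electrocyclisation to the 2H-chromene, with only one phenol oxygen available because C5 still carries Br.

Step 3
Reactants: 5 5-bromo-8-methoxy-2,2-dimethyl-2H-chromene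
Product: 6 8-methoxy-2,2-dimethyl-2H-chromen-5-ol
Conditions: Pd2(dba)3 (cat.), tBuXPhos (cat.), KOH, 1,4-dioxane/H2O, 100 °C; then aq. HCl
Reagents that add atoms: potassium hydroxide, [K+].[OH-]
Why: Palladium-catalysed hydroxylation of an aryl bromide with KOH (Buchwald–Hartwig-type C–O coupling with a bulky biarylphosphine) should convert C5–Br into the phenol, the base-stable chromene alkene being a poor Heck acceptor (cis-disubstituted, next to a quaternary carbon).

Step 4
Reactants: 6 8-methoxy-2,2-dimethyl-2H-chromen-5-ol; 7 4-methoxyphenylglyoxal hydrate [2,2-dihydroxy-1-(4-methoxyphenyl)ethan-1-one]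
Product: 9 rac-cyclic phenylboronate of benzoin 10 (4H-1,3,2-dioxaborin fused to C5–C6 of the chromene: O5–B(Ph)–O–CH[C(=O)C6H4-4-OMe]–C6), via aryl hydrogen phenylboronate 8 (not isolated)
Conditions: PhB(OH)2, EtCO2H (cat.), toluene, reflux, Dean–Stark
Reagents that add atoms: phenylboronic acid, OB(O)c1ccccc1
Why: Phenol 6 condenses with PhB(OH)2 to the aryl hydrogen boronate 8, whose Lewis-acidic boron binds the aldehyde oxygen of the glyoxal (freed from hydrate 7 by azeotropic dehydration), so that the aldehyde carbon is delivered to C6 through a six-membered chair-like transition state (C6–C5–O5–B–O=C) in a boron-templated electrophilic aromatic substitution, after which tautomerisation and loss of water lock the adduct as dioxaborin 9. The closest known reaction type is the phenylboronic acid-mediated ortho-specific hydroxyalkylation of phenols with aldehydes, which gives 2-phenyl-4H-1,3,2-benzodioxaborins. The dioxaborin ring closes by C–C bond formation inside the O5–B–O chelate (formally 6-endo-trig at the boron-bound C=O), its B–O bonds being made by reversible condensation. The one new stereocentre, the carbinol carbon, forms as a racemate with no controlling element and is erased in step 5. The step needs regioselectivity for C6 over C7 and over O-alkylation and chemoselectivity for the aldehyde over the aryl ketone: the O5–B tether reaches only the two carbons ortho to O5, of which C4a is the quaternary ring-fusion atom, the para carbon C8 carries OMe, and the aldehyde is far more electrophilic than the ketone conjugated to the anisyl ring. The boron ring also stops the reaction at mono-addition by holding the benzylic oxygen as a boronate, so that neither a second arylation nor cyclodehydration to a benzofuranone should follow.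

Step 5
Reactants: 9 rac-cyclic phenylboronate of benzoin 10
Product: 11 Dielsianone, via benzoin 10 (not isolated)
Conditions: pinacol, MeOH, rt; then Cu(OAc)2·H2O, AcOH/H2O (4:1), 60 °C, N2
Reagents that add atoms: none
Why: Transesterification to the more stable pinacol boronate frees benzoin 10, and copper(II) acetate should dehydrogenate the α-ketol through its copper enediolate (classical acyloin to 1,2-diketone oxidation) under acidic, base-free conditions that spare the chromene alkene and the phenol and avoid benzilic acid rearrangement of the ortho-hydroxybenzil.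

**Compound list**
1 | 5-bromo-2-methoxyphenol | COc1ccc(Br)cc1O | starting material
2 | 3-chloro-3-methylbut-1-yne | CC(C)(Cl)C#C | starting material
3 | 4-bromo-1-methoxy-2-[(2-methylbut-3-yn-2-yl)oxy]benzene | COc1ccc(Br)cc1OC(C)(C)C#C | intermediate
4 | 3-bromo-6-methoxy-2-(3-methylbuta-1,2-dien-1-yl)phenol (not isolated) | COc1ccc(Br)c(C=C=C(C)C)c1O | intermediate
5 | 5-bromo-8-methoxy-2,2-dimethyl-2H-chromene | COc1ccc(Br)c2C=CC(C)(C)Oc12 | intermediate
6 | 8-methoxy-2,2-dimethyl-2H-chromen-5-ol | COc1ccc(O)c2C=CC(C)(C)Oc12 | intermediate
7 | 4-methoxyphenylglyoxal hydrate, 2,2-dihydroxy-1-(4-methoxyphenyl)ethan-1-one | COc1ccc(cc1)C(=O)C(O)O | starting material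
8 | 8-methoxy-2,2-dimethyl-2H-chromen-5-yl hydrogen phenylboronate (not isolated) | COc1ccc(OB(O)c2ccccc2)c2C=CC(C)(C)Oc12 | intermediate
9 | rac-cyclic phenylboronate of benzoin 10: 4-(4-methoxybenzoyl)-2-phenyl-4H-1,3,2-dioxaborin fused to the chromene, ring O–B(Ph)–O–CH(COAr)–C6–C5, racemic at the CH carbon | COc1ccc(cc1)C(=O)C1OB(c2ccccc2)Oc2c1cc(OC)c1OC(C)(C)C=Cc21 | intermediate
10 | rac-2-hydroxy-2-(5-hydroxy-8-methoxy-2,2-dimethyl-2H-chromen-6-yl)-1-(4-methoxyphenyl)ethan-1-one (not isolated) | COc1ccc(cc1)C(=O)C(O)c1cc(OC)c2OC(C)(C)C=Cc2c1O | intermediate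
11 | Dielsianone, 1-(5-hydroxy-8-methoxy-2,2-dimethyl-2H-chromen-6-yl)-2-(4-methoxyphenyl)ethane-1,2-dione (achiral) | COc1ccc(C(=O)C(=O)c2cc(OC)c3c(c2O)C=CC(C)(C)O3)cc1 | target

**Summary**
Total step count: 5. Longest linear sequence: 5 steps (1 → 3 → 5 → 6 → 9 → 11); glyoxal hydrate 7 is commercial.

**Steps most likely to fail**

Step 4. The glyoxal may be consumed by self-condensation or hemiacetal and oligomer formation faster than boron delivers it to C6, or the acid at reflux may open or oligomerise the 2H-pyran ring. The fallback sets out from chromenol 6 and rejoins the route at 11, joining the fragments at the deoxybenzoin level instead. The bromomagnesium phenoxide of 6 (EtMgBr, toluene) is acylated at C6 by 4-methoxyphenylacetyl chloride under magnesium chelation control (ortho-acylation of a metal phenoxide) to give 1-(5-hydroxy-8-methoxy-2,2-dimethyl-2H-chromen-6-yl)-2-(4-methoxyphenyl)ethan-1-one F1, whose doubly activated methylene is oxidised with SeO2 in aqueous dioxane at 90 °C (Riley oxidation) to 11. The chromene has no allylic C–H, so it should not be attacked.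

Step 5. Oxidation of the electron-rich para-alkoxyphenol ring, retention of copper by the chelating salicyloyl diketone, or incomplete release from boron may compete with clean ketol dehydrogenation. The fallback sets out from 9 and rejoins at 11 with the phenol masked during the oxidation. Compound 9 is transesterified with pinacol and benzoin 10 is isolated. The phenol is converted to its methoxymethyl ether (MOMCl, iPr2NEt, CH2Cl2, 0 °C) to give rac-2-hydroxy-2-[8-methoxy-5-(methoxymethoxy)-2,2-dimethyl-2H-chromen-6-yl]-1-(4-methoxyphenyl)ethan-1-one F2. The carbinol is oxidised with Dess–Martin periodinane (CH2Cl2, rt) to 1-[8-methoxy-5-(methoxymethoxy)-2,2-dimethyl-2H-chromen-6-yl]-2-(4-methoxyphenyl)ethane-1,2-dione F3, and the acetal is removed with HCl in MeOH at 40 °C to give 11.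

Step 3. Reductive loss of bromine, or O-arylation of the product phenoxide by unreacted bromide, may outrun hydroxide transfer at the electron-rich, ortho-substituted C5–Br bond. The fallback sets out from 5 and rejoins at 6 through boron instead of palladium. Bromine–lithium exchange (n-BuLi, THF, −78 °C), trapping with B(OMe)3 and aqueous work-up give (8-methoxy-2,2-dimethyl-2H-chromen-5-yl)boronic acid F4, which is oxidised with alkaline H2O2 at 0 °C to 6; nucleophilic peroxide should leave the electron-rich chromene alkene untouched.

Further compounds
F1 | step 4 | 1-(5-hydroxy-8-methoxy-2,2-dimethyl-2H-chromen-6-yl)-2-(4-methoxyphenyl)ethan-1-one | COc1ccc(CC(=O)c2cc(OC)c3OC(C)(C)C=Cc3c2O)cc1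
F2 | step 5 | rac-2-hydroxy-2-[8-methoxy-5-(methoxymethoxy)-2,2-dimethyl-2H-chromen-6-yl]-1-(4-methoxyphenyl)ethan-1-one | COCOc1c(C(O)C(=O)c2ccc(OC)cc2)cc(OC)c2OC(C)(C)C=Cc12
F3 | step 5 | 1-[8-methoxy-5-(methoxymethoxy)-2,2-dimethyl-2H-chromen-6-yl]-2-(4-methoxyphenyl)ethane-1,2-dione | COCOc1c(C(=O)C(=O)c2ccc(OC)cc2)cc(OC)c2OC(C)(C)C=Cc12
F4 | step 3 | (8-methoxy-2,2-dimethyl-2H-chromen-5-yl)boronic acid | COc1ccc(B(O)O)c2C=CC(C)(C)Oc12
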